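A direct plan would close ring C last by a chiral-acid-catalysed [4+2] union of salicylaldehyde A1, trimethyl orthoformate and vinylchromene A2 through a 4-methoxy ortho-quinone methide, giving 4-methoxyflavan A3; hydrolysis to flavan-4-ol A4, oxidation and desilylation would follow.
Its weakest steps would be:
- the three-component cycloaddition: no enantioselective precedent, and the strong acid could oligomerise the para-alkoxystyrene A2;
- the solvolysis of the C4 methyl ether of A3: ionisation beside an acid-labile C2 aryl ether, a chromene and a prenyl group, with elimination as an exit;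
- the solvolysis–oxidation pair through A4: two steps that would only correct the oxidation level at C4.

The route rests on the C2–C3 bond of ring C. The ring-A acid and the ring-B aldehyde are first joined as an acetal in a temporary 1,3-benzodioxin-4-one ring whose O3–C2 bond is absent from the target; methylenation then supplies C3. In the key step a chiral Brønsted acid ionises this racemic enol acetal, helped by the ring-B oxygen para to C2, to an achiral aryloxocarbenium–enol ion pair that recloses from C3: a Petasis–Ferrier-type [1,3] O-to-C shift that builds ring C, the C4 ketone and (2S)-C2 in one enantioconvergent operation. No acid-sensitive styrene is needed, and C4 is never an ether that must be solvolysed and reoxidised.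

Key step: step 6

The sense of induction of the new key step cannot be predicted; the enantiomer of the catalyst that gives (2S) would be used.

Step 1
Reactants: 1 4-hydroxybenzaldehyde; 2 1,1-diethoxy-3-methylbut-2-ene
Product: 4 2,2-dimethyl-2H-chromene-6-carbaldehyde, via ortho-quinone methide 3 (not isolated)
Conditions: 3-picoline (0.3 equiv), p-xylene, reflux, EtOH distilled off
Reagents that add atoms: none
Why: Base-mediated chromenylation of a phenol with an enal acetal, a known route to 2,2-dimethylchromenes that also serves electron-poor phenols: exchange and loss of two molecules of ethanol should lead to the ortho-dienone 3, whose oxa-6π electrocyclisation closes the pyran ring, and the para formyl group leaves the two ortho positions equivalent.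

Step 2
Reactants: 5 5-bromo-2,4-dihydroxybenzoic acid
Product: 7 5-bromo-4-[(tert-butyldimethylsilyl)oxy]-2-hydroxybenzoic acid, via silyl ester 6 (not isolated)
Conditions: TBSCl (2.2 equiv), imidazole, DMF, 0 °C to rt; then AcOH–THF–H2O, rt
Reagents that add atoms: tert-butyldimethylsilyl chloride, CC(C)(C)[Si](C)(C)Cl
Why: Silylation should take place at the carboxyl group and at the free 4-OH (the 2-OH is tied up in the hydrogen bond to the carbonyl group), and mild hydrolysis of the labile silyl ester 6 should then leave only the aryl silyl ether.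

Step 3
Reactants: 7 5-bromo-4-[(tert-butyldimethylsilyl)oxy]-2-hydroxybenzoic acid; 4 2,2-dimethyl-2H-chromene-6-carbaldehyde
Product: 9 rac-6-bromo-7-[(tert-butyldimethylsilyl)oxy]-2-(2,2-dimethyl-2H-chromen-6-yl)-4H-1,3-benzodioxin-4-one, via bis-silylated acid 8 (not isolated)
Conditions: HMDS, CH2Cl2, rt, then evaporation; 4 (1.05 equiv), TMSOTf (10 mol %), CH2Cl2, −78 to −30 °C; Et3N quench
Reagents that add atoms: none
Why: TMSOTf-catalysed acetalisation of a silylated hydroxy acid with an aldehyde (the union step of Petasis–Ferrier sequences): the silyl ester of 8 should add to the activated aldehyde, the O-silyl hemiacylal should ionise with para-alkoxy assistance, and the aryl silyl ether should close the six-membered acylal ring with loss of hexamethyldisiloxane; the acetal carbon is formed racemic, which is of no consequence.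

Step 4
Reactants: 9 rac-6-bromo-7-[(tert-butyldimethylsilyl)oxy]-2-(2,2-dimethyl-2H-chromen-6-yl)-4H-1,3-benzodioxin-4-one
Product: 10 rac-7-[(tert-butyldimethylsilyl)oxy]-2-(2,2-dimethyl-2H-chromen-6-yl)-6-(3-methylbut-2-en-1-yl)-4H-1,3-benzodioxin-4-one
Conditions: (3-methylbut-2-en-1-yl)zinc bromide (1.5 equiv, prepared from prenyl bromide, Zn dust and LiCl in THF), Pd(OAc)2 (2 mol %), CPhos (4 mol %), THF, rt
Reagents that add atoms: (3-methylbut-2-en-1-yl)zinc bromide, CC(C)=CC[Zn]Br
Why: Negishi cross-coupling of a prenylzinc halide under linear-selective conditions: fast reductive elimination from the primary σ-allyl palladium species bearing the bulky biarylphosphine should give the linear prenyl arene, and the ester-type carbonyl, the silyl ether and the chromene should be tolerated at room temperature.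

Step 5
Reactants: 10 rac-7-[(tert-butyldimethylsilyl)oxy]-2-(2,2-dimethyl-2H-chromen-6-yl)-6-(3-methylbut-2-en-1-yl)-4H-1,3-benzodioxin-4-one
Product: 11 rac-tert-butyl{[2-(2,2-dimethyl-2H-chromen-6-yl)-4-methylidene-6-(3-methylbut-2-en-1-yl)-4H-1,3-benzodioxin-7-yl]oxy}dimethylsilane
Conditions: Cp2TiMe2 (2.5 equiv), toluene, 65 °C, dark; filtration through basic alumina
Reagents that add atoms: dimethyltitanocene, C[Ti](C)(C1C=CC=C1)C1C=CC=C1
Why: Petasis methylenation: Cp2TiMe2 loses methane on heating to the titanium methylidene, which should convert the lactone carbonyl into the exocyclic enol ether by [2+2] addition and cycloreversion, as in the standard preparation of Petasis–Ferrier substrates from 1,3-dioxan-4-ones, the neutral medium sparing the labile acetal, the alkenes and the silyl ether.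

Step 6
Reactants: 11 rac-tert-butyl{[2-(2,2-dimethyl-2H-chromen-6-yl)-4-methylidene-6-(3-methylbut-2-en-1-yl)-4H-1,3-benzodioxin-7-yl]oxy}dimethylsilane
Product: 13 (2S)-7-[(tert-butyldimethylsilyl)oxy]-2-(2,2-dimethyl-2H-chromen-6-yl)-6-(3-methylbut-2-en-1-yl)chroman-4-one, via oxocarbenium enol ion pair 12 (not isolated)
Conditions: imidodiphosphoric acid derived from 3,3′-bis(2,4,6-triethylphenyl)-BINOL (confined chiral Brønsted acid, 5 mol %, as the enantiomer that leads to (2S)-13), toluene (0.02 M), 4 Å MS, −40 to −20 °C; Et3N quench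
Reagents that add atoms: none
Why: Proposed new method: the chiral acid is expected to protonate the enol-ether oxygen O3 of 11 and the C2–O3 bond to ionise, assisted by the ring-B oxygen para to C2, so that both enantiomers of 11 give the same planar aryloxocarbenium–enol cation 12, paired with the chiral imidodiphosphate through the enol O–H, after which the enol carbon C3 adds to C2 and proton loss returns the acid. The closest known reaction types are the Petasis–Ferrier rearrangement of 4-methylene-1,3-dioxanes to tetrahydropyran-4-ones with Me2AlCl, the chiral phosphoric acid catalysed enantioconvergent aza-Petasis–Ferrier rearrangement of hemiaminal vinyl ethers and confined-acid-catalysed Prins cyclisations through aryl oxocarbenium ion pairs; an enantioselective oxygen version on a 1,3-benzodioxine is not established. Ring C closes by 6-endo-trig (enol-endo) attack of C3 on the O1=C2 oxocarbenium, a net [1,3] O-to-C shift in which the temporary O3–C2 bond is exchanged for C3–C2 and O3 ends as the C4 carbonyl oxygen. C2, the only stereocentre, is set by the chiral anion, which holds the twisted cation in its confined pocket so that C3 bonds to the face giving (2S), whatever the configuration of the acetal carbon in 11 was. The step needs heterolysis of C2–O3 and not of C2–O1, and intramolecular C–C bond formation rather than capture by an alkene or by water: only the O3-cleaved ion pair carries a carbon nucleophile within reach, cleavage of C2–O1 is reversible and leads nowhere, and high dilution, molecular sieves and low temperature keep the chromene and prenyl alkenes and the silyl ether out of the reaction. The product ketone is far harder to ionise at C2 than the acetal, so the new centre should persist under the catalytic acid.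

Step 7
Reactants: 13 (2S)-7-[(tert-butyldimethylsilyl)oxy]-2-(2,2-dimethyl-2H-chromen-6-yl)-6-(3-methylbut-2-en-1-yl)chroman-4-one
Product: 14 Dinklagin A, (2S)-2-(2,2-dimethyl-2H-chromen-6-yl)-7-hydroxy-6-(3-methylbut-2-en-1-yl)chroman-4-one
Conditions: Et3N·3HF (3 equiv), THF, 0 °C to rt
Reagents that add atoms: none
Why: Fluoride-mediated desilylation of an aryl silyl ether that is para to the ketone and therefore very labile, under weakly acidic conditions that cannot open ring C by retro-oxa-Michael reaction, so the C2 configuration should be kept.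

**Compound list**

1 | 4-hydroxybenzaldehyde | O=Cc1ccc(O)cc1 | starting material
2 | 1,1-diethoxy-3-methylbut-2-ene | CCOC(OCC)C=C(C)C | starting material
3 | 3-(3-methylbut-2-en-1-ylidene)-4-oxocyclohexa-1,5-diene-1-carbaldehyde (vinyl ortho-quinone methide, not isolated, alkene geometry not defined) | O=CC1=CC(=CC=C(C)C)C(=O)C=C1 | intermediate
4 | 2,2-dimethyl-2H-chromene-6-carbaldehyde | O=Cc1ccc2c(c1)C=CC(C)(C)O2 | intermediate
5 | 5-bromo-2,4-dihydroxybenzoic acid | O=C(O)c1cc(Br)c(O)cc1O | starting material
6 | tert-butyldimethylsilyl 5-bromo-4-[(tert-butyldimethylsilyl)oxy]-2-hydroxybenzoate (not isolated) | CC(C)(C)[Si](C)(C)OC(=O)c1cc(Br)c(O[Si](C)(C)C(C)(C)C)cc1O | intermediate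
7 | 5-bromo-4-[(tert-butyldimethylsilyl)oxy]-2-hydroxybenzoic acid | O=C(O)c1cc(Br)c(O[Si](C)(C)C(C)(C)C)cc1O | intermediate
8 | trimethylsilyl 5-bromo-4-[(tert-butyldimethylsilyl)oxy]-2-[(trimethylsilyl)oxy]benzoate (not isolated) | C[Si](C)(C)OC(=O)c1cc(Br)c(O[Si](C)(C)C(C)(C)C)cc1O[Si](C)(C)C | intermediate
9 | rac-6-bromo-7-[(tert-butyldimethylsilyl)oxy]-2-(2,2-dimethyl-2H-chromen-6-yl)-4H-1,3-benzodioxin-4-one | O=C1OC(c2ccc3c(c2)C=CC(C)(C)O3)Oc2cc(O[Si](C)(C)C(C)(C)C)c(Br)cc21 | intermediate
10 | rac-7-[(tert-butyldimethylsilyl)oxy]-2-(2,2-dimethyl-2H-chromen-6-yl)-6-(3-methylbut-2-en-1-yl)-4H-1,3-benzodioxin-4-one | O=C1OC(c2ccc3c(c2)C=CC(C)(C)O3)Oc2cc(O[Si](C)(C)C(C)(C)C)c(CC=C(C)C)cc21 | intermediate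
11 | rac-tert-butyl{[2-(2,2-dimethyl-2H-chromen-6-yl)-4-methylidene-6-(3-methylbut-2-en-1-yl)-4H-1,3-benzodioxin-7-yl]oxy}dimethylsilane (enol acetal) | C=C1OC(c2ccc3c(c2)C=CC(C)(C)O3)Oc2cc(O[Si](C)(C)C(C)(C)C)c(CC=C(C)C)cc21 | intermediate
12 | {2-(1-hydroxyvinyl)-4-(3-methylbut-2-en-1-yl)-5-[(tert-butyldimethylsilyl)oxy]phenyl}[(2,2-dimethyl-2H-chromen-6-yl)methylidene]oxonium, ion pair with the chiral imidodiphosphate (not isolated) | C=C(O)c1cc(CC=C(C)C)c(O[Si](C)(C)C(C)(C)C)cc1[O+]=Cc1ccc2c(c1)C=CC(C)(C)O2 | intermediate
13 | (2S)-7-[(tert-butyldimethylsilyl)oxy]-2-(2,2-dimethyl-2H-chromen-6-yl)-6-(3-methylbut-2-en-1-yl)chroman-4-one | CC(C)=CCc1cc2c(cc1O[Si](C)(C)C(C)(C)C)O[C@H](c1ccc3c(c1)C=CC(C)(C)O3)CC2=O | intermediate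
14 | Dinklagin A, (2S)-2-(2,2-dimethyl-2H-chromen-6-yl)-7-hydroxy-6-(3-methylbut-2-en-1-yl)chroman-4-one | CC(C)=CCc1cc2c(cc1O)O[C@H](c1ccc3c(c1)C=CC(C)(C)O3)CC2=O | target

Total step count: 7. Longest linear sequence: 6 steps (5 → 7 → 9 → 10 → 11 → 13 → 14; the branch from 1 through 4 is equally long).

Steps most likely to fail:

1. Step 6 (new method). The ion pair may give insufficient facial discrimination, or the acid may start oligomerisation through the chromene alkene. The fallback uses known chemistry and sets out from 11. The classical Petasis–Ferrier rearrangement with Me2AlCl (CH2Cl2, −78 °C) would give rac-7-[(tert-butyldimethylsilyl)oxy]-2-(2,2-dimethyl-2H-chromen-6-yl)-6-(3-methylbut-2-en-1-yl)chroman-4-one F1. Kinetic resolution by asymmetric transfer hydrogenation (RuCl(p-cymene)[(R,R)-TsDPEN], HCO2H–Et3N; the catalyst enantiomer that reduces the (2R)-ketone, (R,R) by analogy with simple aryl ketones) would then convert the unwanted enantiomer into the 2,4-cis (2R,4R)-flavan-4-ol F2. The unreduced (2S)-ketone is 13, where the route is rejoined, at the cost of half of the material.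

2. Step 3. The aryloxocarbenium intermediate may be captured by the chromene alkene, or ring closure by the weakly nucleophilic aryl silyl ether may stay incomplete. The fallback sets out from 4, which would be converted with trimethyl orthoformate (PPTS cat., MeOH) into 6-(dimethoxymethyl)-2,2-dimethyl-2H-chromene F3. Transacetalisation of F3 with acid 7 under thermodynamic control (PPTS cat., toluene, 60 °C, methanol removed on 5 Å MS) would return to the route at 9.

3. Step 4. The allylic zinc reagent may add to the acylal carbonyl, or coupling may occur at the tertiary allyl terminus. The fallback sets out from 9. Stille coupling with allyltributylstannane (Pd(PPh3)4, toluene, 90 °C), which has no regiochemical issue and needs no nucleophilic organometallic, would give rac-7-[(tert-butyldimethylsilyl)oxy]-2-(2,2-dimethyl-2H-chromen-6-yl)-6-(prop-2-en-1-yl)-4H-1,3-benzodioxin-4-one F4. Cross-metathesis of F4 with 2-methylbut-2-ene (second-generation Grubbs catalyst, CH2Cl2, 40 °C) would return to the route at 10.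

**Further compounds**

F1 | step 6 | rac-7-[(tert-butyldimethylsilyl)oxy]-2-(2,2-dimethyl-2H-chromen-6-yl)-6-(3-methylbut-2-en-1-yl)chroman-4-one | CC(C)=CCc1cc2c(cc1O[Si](C)(C)C(C)(C)C)OC(c1ccc3c(c1)C=CC(C)(C)O3)CC2=O
F2 | step 6 | (2R,4R)-7-[(tert-butyldimethylsilyl)oxy]-2-(2,2-dimethyl-2H-chromen-6-yl)-6-(3-methylbut-2-en-1-yl)chroman-4-ol (2,4-cis) | CC(C)=CCc1cc2c(cc1O[Si](C)(C)C(C)(C)C)O[C@@H](c1ccc3c(c1)C=CC(C)(C)O3)C[C@H]2O
F3 | step 3 | 6-(dimethoxymethyl)-2,2-dimethyl-2H-chromene | COC(OC)c1ccc2c(c1)C=CC(C)(C)O2
F4 | step 4 | rac-7-[(tert-butyldimethylsilyl)oxy]-2-(2,2-dimethyl-2H-chromen-6-yl)-6-(prop-2-en-1-yl)-4H-1,3-benzodioxin-4-one | O=C1OC(c2ccc3c(c2)C=CC(C)(C)O3)Oc2cc(O[Si](C)(C)C(C)(C)C)c(CC=C)cc21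
A1 | direct plan | 2-hydroxy-5-(3-methylbut-2-en-1-yl)-4-[(triisopropylsilyl)oxy]benzaldehyde | O=Cc1cc(CC=C(C)C)c(O[Si](C(C)C)(C(C)C)C(C)C)cc1O
A2 | direct plan | 2,2-dimethyl-6-vinyl-2H-chromene | C=Cc1ccc2c(c1)C=CC(C)(C)O2
A3 | direct plan | (2S,4S)-2-(2,2-dimethyl-2H-chromen-6-yl)-4-methoxy-6-(3-methylbut-2-en-1-yl)-7-[(triisopropylsilyl)oxy]chromane | CC(C)=CCc1cc2c(cc1O[Si](C(C)C)(C(C)C)C(C)C)O[C@H](c1ccc3c(c1)C=CC(C)(C)O3)C[C@@H]2OC
A4 | direct plan | (2S,4RS)-2-(2,2-dimethyl-2H-chromen-6-yl)-6-(3-methylbut-2-en-1-yl)-7-[(triisopropylsilyl)oxy]chroman-4-ol | CC(C)=CCc1cc2c(cc1O[Si](C(C)C)(C(C)C)C(C)C)O[C@H](c1ccc3c(c1)C=CC(C)(C)O3)CC2O
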